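Numbering (carotane): C1 quaternary carbon with CH3, C2=C3, C4 carbinol with isopropyl, C5 ring-fusion CH, C6 acyloxy carbon, C7, C8 carbinol with CH3, C9, C10. The five-membered ring is C1–C5 and the seven-membered ring is C1, C5–C10.
Cuts, in retrosynthetic order: the C6–O vanilloyl ester; C2=C3 (metathesis); C4–isopropyl; C4–C5 (aldol) together with C1–vinyl (conjugate addition); the C1–O bond of an oxygen bridge between C1 and C8; the C1–C5 and C7–C8 bonds of a [4+3] cycloadduct.
Enabling feature: C2=C3 is the only alkene and lies in the five-membered ring, flanked by the quaternary C1 and the tertiary carbinol C4. C1 is itself a member of the seven-membered ring and C4 hangs on its ring neighbour C5, so each can bear a vinyl group and the two vinyl groups form a 1,6-diene.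
Forward: the seven-membered ring comes first, from 2,5-dimethylfuran (C1, C8, C9, C10, both methyl groups, O8) and a chlorinated oxyallyl cation (C5, C6, C7, O6). Bridge opening, a vinyl/acrolein three-component coupling and isopropyl addition load the ring, the five-membered ring closes last, and the ester follows.
Stereochemistry: C8 comes from enantioselective deprotonation of the meso bicyclic ketone by a chiral lithium amide; C1 and C5 from the conformational bias that C8 imposes on enone and enolate; C6 from hydride delivery by the C8 hydroxyl; C4 from chelate/Felkin-controlled addition of isopropyl anti to C1.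

Key step: step 12

Assumption: the (S,S) lithium amide is taken to remove the C5 proton of the meso ketone. The sense of induction has to be confirmed on compound 8, and the equally available (R,R) amide is used if it proves opposite.

Step 1
Reactants: 1 2,5-dimethylfuran; 2 1,1,3-trichloroacetone
Product: 4 2,4-dichloro-1,5-dimethyl-8-oxabicyclo[3.2.1]oct-6-en-3-one (C–Cl epimers), via 1,3-dichloro-2-oxyallyl cation 3 (not isolated)
Conditions: Et3N, CF3CH2OH, 0 °C → rt
Reagents that add atoms: none
Why: Loss of HCl from 2 gives the oxyallyl cation 3, which adds across C2 and C5 of the electron-rich furan in a [4+3] cycloaddition (a standard entry to 8-oxabicyclo[3.2.1]oct-6-en-3-ones in trifluoroethanol), so all seven ring carbons, both methyl groups, O6 and O8 arrive at once, the bridge can only be cis and the C–Cl centres are erased in step 2.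

Step 2
Reactants: 4 dichloro cycloadduct
Product: 5 (1R,5S)-1,5-dimethyl-8-oxabicyclo[3.2.1]oct-6-en-3-one (meso)
Conditions: Zn–Cu couple, NH4Cl, MeOH, rt
Reagents that add atoms: none
Why: Reductive dehalogenation of α-chloro ketones by zinc runs through zinc enolates that NH4Cl protonates, spares the alkene, the ketone and the ether bridge and leaves the meso ketone 5.

Step 3
Reactants: 5 meso enone-free bicyclic alkene ketone
Product: 6 (1R,5S)-1,5-dimethyl-8-oxabicyclo[3.2.1]octan-3-one (meso)
Conditions: H2 (1 atm), Pd/C, EtOAc, rt
Reagents that add atoms: none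
Why: Heterogeneous hydrogenation saturates the strained cis-disubstituted alkene (the future C9–C10) far faster than it touches the ketone or the tertiary ether carbons, and the product stays meso.

Step 4
Reactants: 6 meso bicyclic ketone
Product: 8 (1S,5R)-1,5-dimethyl-3-(trimethylsilyloxy)-8-oxabicyclo[3.2.1]oct-2-ene, via lithium enolate 7 (not isolated)
Conditions: (S,S)-bis(1-phenylethyl)amine·HCl, n-BuLi (2 equiv), THF, −78 → 0 °C; 6, −100 °C; TMSCl, −100 → −78 °C
Reagents that add atoms: chlorotrimethylsilane, C[Si](C)(C)Cl
Why: Enantioselective deprotonation of a meso ketone by a C2-symmetric chiral lithium amide in the presence of LiCl, established for 8-oxabicyclo[3.2.1]octan-3-ones and tropinone, removes the axial proton at C5 (the CH2 next to the S-configured bridgehead) rather than its mirror image at C7, and O-silylation fixes this choice, which decides that C1–O will break and that C8 survives as the R carbinol carbon.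

Step 5
Reactants: 8 enol silane
Product: 9 (R)-3,6-dimethyl-6-(trimethylsilyloxy)cyclohept-2-en-1-one
Conditions: TMSOTf (10 mol %), 2,6-di-tert-butyl-4-methylpyridine (15 mol %), CH2Cl2, −78 → −20 °C
Reagents that add atoms: none
Why: TMSOTf silylates the bridging oxygen and the enol silane pushes it out of C1 (Lewis acid induced β-elimination of a β-alkoxy enol silane, known from the opening of oxabicyclic ketones with silyl triflates and from the unmasking of silyloxydiene cycloadducts), the O-silylated enone passes its silyl group on so that the triflate acts as a catalyst, the net O6-to-O8 silyl shift is downhill because an enol silane becomes a conjugated ketone, and the C8–O bond is never broken so that C8 keeps its configuration.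

Step 6
Reactants: 9 enone; 10 vinylmagnesium bromide; 11 acrolein
Product: 14 (2R,3S,6R)-3-ethenyl-6-hydroxy-2-(1-hydroxyprop-2-en-1-yl)-3,6-dimethylcycloheptan-1-one (both C4 carbinol epimers), via magnesium enolate 12 (not isolated), via C8-O-TMS aldol 13 (not isolated)
Conditions: 10, CuBr·SMe2 (20 mol %), THF/Me2S, −78 → −40 °C; 11 (freshly distilled), −78 °C; aq NH4Cl; then citric acid (cat.), MeOH, 0 °C
Reagents that add atoms: vinylmagnesium bromide 10, C=C[Mg]Br; acrolein 11, C=CC=O
Why: Copper-catalysed conjugate addition of a Grignard reagent with aldol trapping of the enolate (three-component coupling): 9 should react through the chair conformer that keeps the C8 methyl equatorial and the C8 silyloxy group axial on the β face, in which axial attack at C1 comes from the α face (cis to the C8 methyl, anti to the silyloxy group) and sets 1S, the enolate 12 then holds the new vinyl group pseudo-axial on the α face so that acrolein bonds to C5 from the β face, trans to vinyl, the C4 carbinol configuration does not matter because it is oxidised in step 10, and the methanolysis removes only the labile tertiary TMS ether.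

Step 7
Reactants: 14 keto diol
Product: 15 (2R,3S,6R)-2-[1-(tert-butyldimethylsilyloxy)prop-2-en-1-yl]-3-ethenyl-6-hydroxy-3,6-dimethylcycloheptan-1-one
Conditions: TBSOTf (1.05 equiv), 2,6-lutidine, CH2Cl2, −78 °C
Reagents that add atoms: tert-butyldimethylsilyl triflate, CC(C)(C)[Si](C)(C)OS(=O)(=O)C(F)(F)F
Why: Silyl triflate silylation at low temperature discriminates the secondary allylic C4–OH from the tertiary C8–OH on steric grounds, and it masks the only hydroxyl that could steer the next reduction to the wrong face.

Step 8
Reactants: 15 β-hydroxy ketone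
Product: 16 (1S,3R,6S,7S)-7-[1-(tert-butyldimethylsilyloxy)prop-2-en-1-yl]-6-ethenyl-3,6-dimethylcycloheptane-1,3-diol
Conditions: Me4NBH(OAc)3, MeCN/AcOH, −30 → −10 °C
Reagents that add atoms: none
Why: Evans–Saksena reduction: triacetoxyborohydride is too weak to reduce the ketone on its own, exchanges an acetate for the pseudo-axial tertiary C8–OH on the β face and hands its hydride to C6 from that face, which sets 6S (6α-OH, 1,3-anti to O8), the opposite of what an external hydride coming from the open α face would give.

Step 9
Reactants: 16 silyl ether diol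
Product: 17 (1S,3R,6S,7S)-6-ethenyl-7-(1-hydroxyprop-2-en-1-yl)-3,6-dimethylcycloheptane-1,3-diol
Conditions: HF·pyridine, pyridine, THF, 0 °C → rt
Reagents that add atoms: none
Why: Fluoride-driven cleavage of the silyl ether under pyridine buffering frees C4–OH without ionising the allylic or tertiary alcohols.

Step 10
Reactants: 17 triol
Product: 18 1-[(1S,2S,4R,7S)-7-ethenyl-2,4-dihydroxy-4,7-dimethylcycloheptyl]prop-2-en-1-one
Conditions: MnO2 (activated, excess), CH2Cl2, rt
Reagents that add atoms: none
Why: MnO2 oxidises allylic alcohols selectively, so only C4–OH reacts while the saturated secondary C6–OH and the tertiary C8–OH stay, both carbinol epimers converge on one vinyl ketone, and the neutral heterogeneous medium should neither epimerise C5 nor trigger oxa-Michael closure of O6 on the enone.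

Step 11
Reactants: 18 vinyl ketone; 19 isopropylmagnesium chloride
Product: 20 (1S,3R,6S,7S)-6-ethenyl-7-[(3S)-3-hydroxy-4-methylpent-1-en-3-yl]-3,6-dimethylcycloheptane-1,3-diol
Conditions: CeCl3 (5 equiv), 19 (4.5 equiv), THF, −78 °C; then 18, −78 °C; aq NH4Cl
Reagents that add atoms: isopropylmagnesium chloride 19, CC(C)[Mg]Cl
Why: Organocerium addition to an enone: the oxophilic, weakly basic reagent favours 1,2-addition over conjugate addition, enolisation and β-hydride reduction, the cerium alkoxide formed at O6 chelates the C4 carbonyl oxygen (Cram chelate, same sense as the Felkin–Anh model with the quaternary C1 as large group), one carbonyl face is walled off by C1 and its vinyl group, and isopropyl therefore enters from the side of H5 and sets 4S, which is why isopropyl and not vinyl is the group introduced last.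

Step 12
Reactants: 20 C1,C4-divinyl cycloheptane triol
Product: 21 (3S,3aS,4S,6R,8aS)-6,8a-dimethyl-3-(propan-2-yl)-3,3a,4,5,6,7,8,8a-octahydroazulene-3,4,6-triol
Conditions: second-generation Grubbs catalyst (5–10 mol %), 1,4-benzoquinone (10 mol %), CH2Cl2 (2 mM), 40 °C, argon sparge
Reagents that add atoms: none
Why: The ruthenium methylidene takes up the C4 vinyl group, whose free allylic hydroxyl speeds the loading, by [2+2] cycloaddition and cycloreversion, and the new alkylidene closes on the C1 vinyl group through a second metallacyclobutane that collapses to C2=C3 and returns the methylidene while ethylene escapes. The closest known reaction type is ring-closing metathesis of 1,6-dienes to cyclopentenes that carry an allylic quaternary carbon on one side and an allylic carbinol on the other. The five-membered ring closes by intramolecular alkene metathesis between two monosubstituted alkenes, one on C1 and one on C4, the substituent of the neighbouring ring atom C5, and the new alkene can only be cis inside the ring. No stereocentre is made and none is at risk, because C1, C4, C5, C6 and C8 are sp3 centres that are neither acidic nor ionisable in the neutral medium. The step needs cyclisation to beat cross-metathesis and alkene migration: the bulky C4 substituent keeps both arms equatorial on the seven-membered ring (dihedral near 60°, small enough for a trans fusion), the only rotamer about C4–C5 that places the small hydroxyl between C1 and C6 points the C4 vinyl at the C1 vinyl, both alkenes are too hindered to dimerise, and dilution, ethylene removal and the quinone additive take care of the rest.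

Step 13
Reactants: 22 vanillic acid
Product: 24 4-(tert-butyldimethylsilyloxy)-3-methoxybenzoic acid, via bis-silylated vanillic acid 23 (not isolated)
Conditions: TBSCl (2.2 equiv), imidazole, DMF, rt; then AcOH/THF/H2O, rt
Reagents that add atoms: tert-butyldimethylsilyl chloride, CC(C)(C)[Si](C)(C)Cl
Why: Both acidic hydroxyls are silylated and the much more labile silyl ester is then hydrolysed selectively, a standard way to an O-silyl hydroxybenzoic acid.

Step 14
Reactants: 21 bicyclic triol; 24 O-silyl vanillic acid
Product: 25 (3S,3aS,4S,6R,8aS)-3,6-dihydroxy-6,8a-dimethyl-3-(propan-2-yl)-3,3a,4,5,6,7,8,8a-octahydroazulen-4-yl 4-(tert-butyldimethylsilyloxy)-3-methoxybenzoate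
Conditions: DCC, DMAP, CH2Cl2, rt
Reagents that add atoms: none
Why: Steglich esterification: the acylpyridinium derived from 24 can only reach the equatorial secondary C6–OH, the tertiary C4 and C8 hydroxyls being inert under these conditions, as is usual for polyols of this kind.

Step 15
Reactants: 25 silyl-protected ester
Product: 26 (3S,3aS,4S,6R,8aS)-3,6-dihydroxy-6,8a-dimethyl-3-(propan-2-yl)-3,3a,4,5,6,7,8,8a-octahydroazulen-4-yl 4-hydroxy-3-methoxybenzoate (CNP0113302.1)
Conditions: TBAF, AcOH, THF, 0 °C
Reagents that add atoms: none
Why: Aryl silyl ethers are the most fluoride-labile silyl ethers, and acetic acid buffering keeps the phenoxide from attacking the ester and avoids any acid strong enough to ionise the tertiary allylic C4–OH.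

Compound list
1 | 2,5-dimethylfuran | Cc1ccc(C)o1 | starting material
2 | 1,1,3-trichloroacetone | ClCC(=O)C(Cl)Cl | starting material
3 | 1,3-dichloro-2-oxyallyl cation | [O-]C(=CCl)[CH+]Cl | intermediate
4 | 2,4-dichloro-1,5-dimethyl-8-oxabicyclo[3.2.1]oct-6-en-3-one (C–Cl epimers) | C[C@]12C=C[C@](C)(O1)C(Cl)C(=O)C2Cl | intermediate
5 | (1R,5S)-1,5-dimethyl-8-oxabicyclo[3.2.1]oct-6-en-3-one (meso) | C[C@]12C=C[C@](C)(O1)CC(=O)C2 | intermediate
6 | (1R,5S)-1,5-dimethyl-8-oxabicyclo[3.2.1]octan-3-one (meso) | C[C@]12CC[C@](C)(O1)CC(=O)C2 | intermediate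
7 | lithium (1S,5R)-1,5-dimethyl-8-oxabicyclo[3.2.1]oct-2-en-3-olate | C[C@]12CC[C@](C)(O1)C=C([O-])C2.[Li+] | intermediate
8 | (1S,5R)-1,5-dimethyl-3-(trimethylsilyloxy)-8-oxabicyclo[3.2.1]oct-2-ene | C[C@]12CC[C@](C)(O1)C=C(O[Si](C)(C)C)C2 | intermediate
9 | (R)-3,6-dimethyl-6-(trimethylsilyloxy)cyclohept-2-en-1-one | O=C1C[C@](C)(O[Si](C)(C)C)CCC(C)=C1 | intermediate
10 | vinylmagnesium bromide | C=C[Mg]Br | starting material
11 | acrolein | C=CC=O | starting material
12 | bromomagnesium (3S,6R)-3-ethenyl-3,6-dimethyl-6-(trimethylsilyloxy)cyclohept-1-en-1-olate | Br[Mg]OC1=C[C@](C)(C=C)CC[C@@](C)(O[Si](C)(C)C)C1 | intermediate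
13 | (2R,3S,6R)-3-ethenyl-2-(1-hydroxyprop-2-en-1-yl)-3,6-dimethyl-6-(trimethylsilyloxy)cycloheptan-1-one (C4 epimers) | O=C1C[C@](C)(O[Si](C)(C)C)CC[C@@](C)(C=C)[C@@H]1C(O)C=C | intermediate
14 | (2R,3S,6R)-3-ethenyl-6-hydroxy-2-(1-hydroxyprop-2-en-1-yl)-3,6-dimethylcycloheptan-1-one (C4 epimers) | O=C1C[C@](C)(O)CC[C@@](C)(C=C)[C@@H]1C(O)C=C | intermediate
15 | (2R,3S,6R)-2-[1-(tert-butyldimethylsilyloxy)prop-2-en-1-yl]-3-ethenyl-6-hydroxy-3,6-dimethylcycloheptan-1-one (C4 epimers) | O=C1C[C@](C)(O)CC[C@@](C)(C=C)[C@@H]1C(O[Si](C)(C)C(C)(C)C)C=C | intermediate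
16 | (1S,3R,6S,7S)-7-[1-(tert-butyldimethylsilyloxy)prop-2-en-1-yl]-6-ethenyl-3,6-dimethylcycloheptane-1,3-diol (C4 epimers) | O[C@H]1C[C@](C)(O)CC[C@@](C)(C=C)[C@@H]1C(O[Si](C)(C)C(C)(C)C)C=C | intermediate
17 | (1S,3R,6S,7S)-6-ethenyl-7-(1-hydroxyprop-2-en-1-yl)-3,6-dimethylcycloheptane-1,3-diol (C4 epimers) | O[C@H]1C[C@](C)(O)CC[C@@](C)(C=C)[C@@H]1C(O)C=C | intermediate
18 | 1-[(1S,2S,4R,7S)-7-ethenyl-2,4-dihydroxy-4,7-dimethylcycloheptyl]prop-2-en-1-one | O[C@H]1C[C@](C)(O)CC[C@@](C)(C=C)[C@@H]1C(=O)C=C | intermediate
19 | isopropylmagnesium chloride | CC(C)[Mg]Cl | starting material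
20 | (1S,3R,6S,7S)-6-ethenyl-7-[(3S)-3-hydroxy-4-methylpent-1-en-3-yl]-3,6-dimethylcycloheptane-1,3-diol | O[C@H]1C[C@](C)(O)CC[C@@](C)(C=C)[C@@H]1[C@](O)(C(C)C)C=C | intermediate
21 | (3S,3aS,4S,6R,8aS)-6,8a-dimethyl-3-(propan-2-yl)-3,3a,4,5,6,7,8,8a-octahydroazulene-3,4,6-triol | O[C@H]1C[C@](C)(O)CC[C@@]2(C)C=C[C@@](O)(C(C)C)[C@H]12 | intermediate
22 | vanillic acid | COc1cc(C(=O)O)ccc1O | starting material
23 | tert-butyldimethylsilyl 4-(tert-butyldimethylsilyloxy)-3-methoxybenzoate | COc1cc(C(=O)O[Si](C)(C)C(C)(C)C)ccc1O[Si](C)(C)C(C)(C)C | intermediate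
24 | 4-(tert-butyldimethylsilyloxy)-3-methoxybenzoic acid | COc1cc(C(=O)O)ccc1O[Si](C)(C)C(C)(C)C | intermediate
25 | (3S,3aS,4S,6R,8aS)-3,6-dihydroxy-6,8a-dimethyl-3-(propan-2-yl)-3,3a,4,5,6,7,8,8a-octahydroazulen-4-yl 4-(tert-butyldimethylsilyloxy)-3-methoxybenzoate | COc1cc(C(=O)O[C@H]2C[C@](C)(O)CC[C@@]3(C)C=C[C@@](O)(C(C)C)[C@H]23)ccc1O[Si](C)(C)C(C)(C)C | intermediate
26 | (3S,3aS,4S,6R,8aS)-3,6-dihydroxy-6,8a-dimethyl-3-(propan-2-yl)-3,3a,4,5,6,7,8,8a-octahydroazulen-4-yl 4-hydroxy-3-methoxybenzoate | COc1cc(C(=O)O[C@H]2C[C@](C)(O)CC[C@@]3(C)C=C[C@@](O)(C(C)C)[C@H]23)ccc1O | target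

Total step count: 15. Longest linear sequence: 14 (steps 1–12, 14 and 15; step 13 prepares the acid in parallel).

**Steps most likely to fail**

**Step 11.** Conjugate addition at the unhindered terminal carbon of the vinyl ketone may outrun attack on the carbonyl, which is flanked by the neopentyl-type C5. β-Hydride transfer from the isopropyl reagent is a second competitor. Deprotonation at C5 is a third, followed by retro-aldol opening or loss of O6. The fallback reverses the order of ring closure and isopropyl addition while keeping the same metathesis disconnection.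
- It sets out from 18. Ring-closing metathesis of the C1 vinyl group with the acryloyl alkene (second-generation Hoveyda–Grubbs catalyst, toluene, 80 °C) should give the trans-fused cyclopentenone (3aS,4S,6R,8aS)-4,6-dihydroxy-6,8a-dimethyl-4,5,6,7,8,8a-hexahydroazulen-3(3aH)-one F1.
- In this enone the β-carbon C2 sits next to the quaternary C1 and is shielded, whereas the carbonyl is exposed.
- The isopropylcerium reagent of step 11 should then add 1,2 from the α face, opposite the angular C1 methyl group. The fallback comes back to the route at 21.

**Step 6.** Several things may go wrong here: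
- poor facial selectivity at C1 or C5, if conformers other than the one with the equatorial C8 methyl take part;
- competing 1,2-addition;
- base-induced loss of the C8 silyloxy group through the C7 enolate;
- a sluggish or reversible aldol at the hindered C5.

The fallback separates the two bond formations.
- It sets out from 9. Reagent 10 with CuBr·SMe2 and TMSCl in THF at −78 °C should give the enol silane (3S,6R)-3-ethenyl-3,6-dimethyl-1,6-bis(trimethylsilyloxy)cyclohept-1-ene F2. This compound can be purified and freed from any C1 epimer.
- A Mukaiyama aldol addition of F2 to 11 (BF3·OEt2, CH2Cl2, −78 °C) then proceeds through an open transition state. In it the aldehyde–Lewis acid complex has to avoid the pseudo-axial vinyl group.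
- The methanolysis of step 6 follows, and the fallback comes back to the route at 14.

**Step 4.** Incomplete discrimination between the two enantiotopic α-protons, or equilibration of the enolate before silylation, would erode the enantiomeric purity on which all later centres depend. The fallback gives up the desymmetrisation and takes the absolute configuration from a catalyst.
- It sets out from 6. LDA and TMSCl give the racemic enol silane rac-1,5-dimethyl-3-(trimethylsilyloxy)-8-oxabicyclo[3.2.1]oct-2-ene F3.
- The conditions of step 5 turn F3 into the racemic enone rac-3,6-dimethyl-6-(trimethylsilyloxy)cyclohept-2-en-1-one F4.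
- Diethyl(vinyl)aluminium (from 10 and Et2AlCl, about half an equivalent), Cu(OTf)2 and a chiral sulfonate-bearing imidazolinium salt as carbene precursor then add vinyl to the α face of C1. This is the known copper-catalysed enantioselective conjugate addition of alkenylaluminium reagents to β-methyl cycloalkenones.
- The R enone, for which catalyst and substrate preferences agree, should be consumed first. It gives the diethylaluminium enolate of (3S,6R)-3-ethenyl-3,6-dimethyl-6-(trimethylsilyloxy)cycloheptanone F5.
- F5 is trapped with 11 as in step 6. Methanolysis and chromatographic removal of the unreacted S enone and of minor diastereomers follow, and the fallback comes back to the route at 14.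

Further compounds
F1 | step 11 | (3aS,4S,6R,8aS)-4,6-dihydroxy-6,8a-dimethyl-4,5,6,7,8,8a-hexahydroazulen-3(3aH)-one | O[C@H]1C[C@](C)(O)CC[C@@]2(C)C=CC(=O)[C@H]12
F2 | step 6 | (3S,6R)-3-ethenyl-3,6-dimethyl-1,6-bis(trimethylsilyloxy)cyclohept-1-ene | C[Si](C)(C)OC1=C[C@](C)(C=C)CC[C@@](C)(O[Si](C)(C)C)C1
F3 | step 4 | rac-1,5-dimethyl-3-(trimethylsilyloxy)-8-oxabicyclo[3.2.1]oct-2-ene | CC12CCC(C)(O1)C=C(O[Si](C)(C)C)C2
F4 | step 4 | rac-3,6-dimethyl-6-(trimethylsilyloxy)cyclohept-2-en-1-one | O=C1CC(C)(O[Si](C)(C)C)CCC(C)=C1
F5 | step 4 | diethylaluminium (3S,6R)-3-ethenyl-3,6-dimethyl-6-(trimethylsilyloxy)cyclohept-1-en-1-olate | CC[Al](CC)OC1=C[C@](C)(C=C)CC[C@@](C)(O[Si](C)(C)C)C1
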